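**Plan**

Target: achiral 2-methoxy-6-(14-carboxytetradecyl)-1,4-benzoquinone. Quinone numbering used below: C1=O lies between C2–OMe and C6–chain; C3–H; C4=O; C5–H.
Retrosynthesis: (i) the tert-butyl ester C–O bond; (ii) ring bond C4–C5, with a C1–C4 σ bond redrawn, so that C1–C4 become a 4-hydroxy-3-methoxycyclobutenone and C5=C6 its 1-alkylvinyl group; (iii) C1–C6, giving 3-methoxycyclobutenedione and a 2-lithio-1-alkene; (iv) the vinyl C–I bond, then C15–C16 of the chain.
Enabling feature: the contiguous sp2 array C1(=O)–C2(OMe)=C3H–C4(=O) of the quinone ring is a methoxycyclobutenedione opened at C1–C4, and C5H=C6(chain) is a 1,1-disubstituted vinyl unit, so one carbonyl addition encodes the whole substitution pattern.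
Forward: dimethyl squarate gives the methyl semisquarate; 15-bromopentadecanoic acid gives the C17 ynoic acid, then the 2-iodo-1-alkene, then its tert-butyl ester. The derived alkenyllithium adds to the semisquarate (chain joined before ring closure). The only ring is then made by thermal 4π opening and 6π closure and oxidised to the quinone; ester acidolysis ends the route.
Stereochemistry: the target has no stereocentre and no stereogenic double bond; the one racemic carbinol centre formed on the way is destroyed when the ring closes.

Key step: step 6

Remark: because the target is achiral, "single enantiomer" sets no requirement; lithium salts of a product that are only protonated on work-up are treated as that product and carry no number.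

**Route**

Step 1
Reactants: 1 dimethyl squarate
Product: 3 3-methoxycyclobut-3-ene-1,2-dione, via hydroxycyclobutenone 2 (not isolated)
Conditions: LiAlH(OtBu)3 (1.05 equiv), THF, −78 °C; 1 M HCl quench; crude 2 then conc. HCl (cat.), CH2Cl2, rt
Reagents that add atoms: water, O (delivers the new carbonyl oxygen; the carbinol oxygen of 2 leaves as water)
Why: The hindered alkoxyaluminium hydride should reduce one of the two equivalent carbonyls 1,2 to the racemic carbinol 2, and acid-promoted ionisation to a methoxy-stabilised cyclobutenyl cation, capture by water and loss of methanol (enol-ether hydrolysis, the standard conversion of squarate adducts into cyclobutenediones) should leave semisquarate 3 and erase that stereocentre.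

Step 2
Reactants: 4 15-bromopentadecanoic acid; 5 lithium acetylide–ethylenediamine complex
Product: 6 heptadec-16-ynoic acid
Conditions: 5 (3 equiv), DMSO, 10 °C to rt; 1 M HCl work-up
Reagents that add atoms: none
Why: SN2 alkylation of the acetylide at the primary bromide in DMSO (acetylide alkylation), the first equivalent only forming the unreactive carboxylate, should add the two carbons that become C6 and C5 of the ring.

Step 3
Reactants: 6 heptadec-16-ynoic acid
Product: 7 16-iodoheptadec-16-enoic acid
Conditions: NaI (2 equiv), TMSCl (2 equiv), H2O (1 equiv), MeCN/CH2Cl2, rt, short reaction time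
Reagents that add atoms: sodium iodide, [Na+].[I-]
Why: Markovnikov hydroiodination of the terminal alkyne by HI made in situ should place iodine on the internal carbon through the more substituted vinyl cation and stop at the 2-iodo-1-alkene under limited stoichiometry; no stereo-element is formed.

Step 4
Reactants: 7 16-iodoheptadec-16-enoic acid
Product: 8 tert-butyl 16-iodoheptadec-16-enoate
Conditions: tert-butyl 2,2,2-trichloroacetimidate (2 equiv), CH2Cl2, rt, no catalyst
Reagents that add atoms: tert-butyl 2,2,2-trichloroacetimidate, CC(C)(C)OC(=N)C(Cl)(Cl)Cl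
Why: Self-catalysed O-alkylation of the carboxylic acid by the trichloroacetimidate (tert-butyl cation transfer, trichloroacetamide as leaving group) should leave the vinyl iodide untouched and give an ester that is hindered enough for the low-temperature organolithium step and acid-removable at the end.

Step 5
Reactants: 8 tert-butyl 16-iodoheptadec-16-enoate; 3 3-methoxycyclobut-3-ene-1,2-dione
Product: 10 (±)-tert-butyl 16-(1-hydroxy-2-methoxy-4-oxocyclobut-2-en-1-yl)heptadec-16-enoate, via alkenyllithium 9 (not isolated)
Conditions: t-BuLi (2.0 equiv), THF/Et2O/pentane 4:1:1, −100 °C, 5 min; transfer into 3 (1.2 equiv), THF, −100 to −78 °C; sat. NH4Cl at −78 °C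
Reagents that add atoms: none
Why: Iodine–lithium exchange should be complete within minutes at −100 °C, faster than attack on or enolisation of the remote tert-butyl ester, and the alkenyllithium should then add 1,2 to the carbonyl of 3 that is bonded to the methoxy-bearing carbon rather than to the vinylogous-ester carbonyl (the known regiochemistry of organolithium addition to 3-alkoxycyclobutenediones), giving a racemic carbinol whose stereocentre is erased in step 6.

Step 6
Reactants: 10 (±)-tert-butyl 16-(1-hydroxy-2-methoxy-4-oxocyclobut-2-en-1-yl)heptadec-16-enoate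
Product: 14 tert-butyl 15-(5-methoxy-3,6-dioxocyclohexa-1,4-dien-1-yl)pentadecanoate, via dienylketene 11 (not isolated), via cyclohexadienone 12 (not isolated), via hydroquinone 13 (not isolated)
Conditions: degassed PhMe (0.02 M), 110 °C, Ar; cool to rt; Ag2O (3 equiv), Na2SO4, rt
Reagents that add atoms: none
Why: Heating should open the cyclobutenone by conrotatory 4π electrocyclic cleavage of the bond between the carbinol carbon and the ring carbonyl, the donor hydroxyl rotating outward so that the 1-alkylvinyl group turns inward and ketene 11 forms with ketenyl and vinyl groups cis. This triene (vinyl C=C, the C(OMe)=C(OH) bond, the ketene C=C) should close the six-membered carbocycle by thermal disrotatory 6π electrocyclisation, forming the C4–C5 bond between the ketene carbon and the vinyl CH2, and dienone 12 should tautomerise to hydroquinone 13, aromatisation making the sequence irreversible. Ag2O then removes two hydrogens to give the quinone. The closest known reaction type is the thermal ring expansion of 4-alkenyl-4-hydroxycyclobutenones to hydroquinones followed by oxidation (the alkenyl variant of the Moore rearrangement). No stereocentre is formed, and the racemic carbinol carbon of 10 becomes the sp2 C1. The selectivity needed is regiochemical and is fixed by connectivity, because the carbinol carbon is bonded both to the methoxy carbon and to the chain-bearing vinyl carbon, so OMe (C2) and chain (C6) must flank C1=O; torquoselective outward rotation of OH secures the cis-dienylketene, and intramolecular 6π closure should outpace capture of the ketene by the hydroxyl.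

Step 7
Reactants: 14 tert-butyl 15-(5-methoxy-3,6-dioxocyclohexa-1,4-dien-1-yl)pentadecanoate
Product: 15 15-(5-methoxy-3,6-dioxocyclohexa-1,4-dien-1-yl)pentadecanoic acid
Conditions: TFA/CH2Cl2 1:4, 0 °C to rt
Reagents that add atoms: none
Why: Acidolysis of the tert-butyl ester (E1 loss of isobutene through the tert-butyl cation) should free the acid under conditions to which the methoxyquinone, a vinylogous ester with no acid-labile group, is inert.

**Compound list**

1 | dimethyl squarate (3,4-dimethoxycyclobut-3-ene-1,2-dione) | COC1=C(OC)C(=O)C1=O | starting material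
2 | (±)-4-hydroxy-2,3-dimethoxycyclobut-2-en-1-one | COC1=C(OC)C(=O)C1O | intermediate
3 | 3-methoxycyclobut-3-ene-1,2-dione | COC1=CC(=O)C1=O | intermediate
4 | 15-bromopentadecanoic acid | BrCCCCCCCCCCCCCCC(=O)O | starting material
5 | lithium acetylide–ethylenediamine complex | [Li]C#C.NCCN | starting material
6 | heptadec-16-ynoic acid | C#CCCCCCCCCCCCCCCC(=O)O | intermediate
7 | 16-iodoheptadec-16-enoic acid | C=C(I)CCCCCCCCCCCCCCC(=O)O | intermediate
8 | tert-butyl 16-iodoheptadec-16-enoate | C=C(I)CCCCCCCCCCCCCCC(=O)OC(C)(C)C | intermediate
9 | tert-butyl 16-lithioheptadec-16-enoate | [Li]C(=C)CCCCCCCCCCCCCCC(=O)OC(C)(C)C | intermediate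
10 | (±)-tert-butyl 16-(1-hydroxy-2-methoxy-4-oxocyclobut-2-en-1-yl)heptadec-16-enoate | C=C(CCCCCCCCCCCCCCC(=O)OC(C)(C)C)C1(O)C(OC)=CC1=O | intermediate
11 | tert-butyl (17Z)-17-hydroxy-18-methoxy-16-methylidene-20-oxoicosa-17,19-dienoate (dienylketene) | O=C=C/C(OC)=C(O)\C(=C)CCCCCCCCCCCCCCC(=O)OC(C)(C)C | intermediate
12 | tert-butyl 15-(2-hydroxy-3-methoxy-5-oxocyclohexa-1,3-dien-1-yl)pentadecanoate | COC1=CC(=O)CC(CCCCCCCCCCCCCCC(=O)OC(C)(C)C)=C1O | intermediate
13 | tert-butyl 15-(2,5-dihydroxy-3-methoxyphenyl)pentadecanoate | COc1cc(O)cc(CCCCCCCCCCCCCCC(=O)OC(C)(C)C)c1O | intermediate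
14 | tert-butyl 15-(5-methoxy-3,6-dioxocyclohexa-1,4-dien-1-yl)pentadecanoate | COC1=CC(=O)C=C(CCCCCCCCCCCCCCC(=O)OC(C)(C)C)C1=O | intermediate
15 | 15-(5-methoxy-3,6-dioxocyclohexa-1,4-dien-1-yl)pentadecanoic acid (achiral) | COC1=CC(=O)C=C(CCCCCCCCCCCCCCC(=O)O)C1=O | target

**Summary**

Total step count: 7. Longest linear sequence: 6 steps (4 to 15, steps 2–7); step 1 is a one-step side branch.

Steps most likely to fail:

Step 5. The alkenyllithium may be consumed by proton transfer from the α-CH2 of the tert-butyl ester, or acylated by it, before it meets the dione; it may also add to the other carbonyl or in conjugate fashion at the ring CH. Fallback (esterification moved behind the C–C bond formation, the carboxylate acting as its own protecting group): it sets out from 7. MeLi (1 equiv) in THF at −78 °C gives lithium 16-iodoheptadec-16-enoate F1. t-BuLi (2 equiv) at −100 °C converts this into lithium 16-lithioheptadec-16-enoate F2, which has no electrophilic or readily enolised site at that temperature. Addition to 3 and a pH 5 phosphate quench should give (±)-16-(1-hydroxy-2-methoxy-4-oxocyclobut-2-en-1-yl)heptadec-16-enoic acid F3. Uncatalysed esterification with tert-butyl 2,2,2-trichloroacetimidate then returns to the route at 10.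

Step 6. The ketene may be captured by the free tertiary hydroxyl (lactonisation to a butenolide), 10 may lose methanol under trace acid before it ring-opens, or the electron-rich hydroquinone may oligomerise oxidatively at 110 °C. Fallback (the cascade is made to end at a mono-protected hydroquinone and the quinone is unveiled by oxidative desilylation): it sets out from 10. TMSCl/Et3N/DMAP in CH2Cl2 gives (±)-tert-butyl 16-[2-methoxy-4-oxo-1-(trimethylsilyloxy)cyclobut-2-en-1-yl]heptadec-16-enoate F4. Heating in toluene at 110 °C should lead through the ketene tert-butyl (17Z)-18-methoxy-16-methylidene-20-oxo-17-(trimethylsilyloxy)icosa-17,19-dienoate F5 and the dienone tert-butyl 15-[3-methoxy-5-oxo-2-(trimethylsilyloxy)cyclohexa-1,3-dien-1-yl]pentadecanoate F6 to the phenol tert-butyl 15-[5-hydroxy-3-methoxy-2-(trimethylsilyloxy)phenyl]pentadecanoate F7. CAN in MeCN/H2O at 0 °C oxidises F7 with loss of the silyl group, and the route is rejoined at 14.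

Step 3. A second HI addition may give the geminal diiodide, acid may move the double bond into the internal 2-iodo-2-alkenes, or conversion may stall because the C17 acid dissolves poorly. Fallback (syn-bromoboration and protodeboronation on the ester in place of ionic HX addition): it sets out from 6. tert-Butyl 2,2,2-trichloroacetimidate gives tert-butyl heptadec-16-ynoate F8. B-bromo-9-BBN in CH2Cl2 at 0 °C adds B–Br across the alkyne, bromine on the internal carbon, to give tert-butyl (16Z)-17-(9-borabicyclo[3.3.1]nonan-9-yl)-16-bromoheptadec-16-enoate F9. Protonolysis of the C–B bond with acetic acid gives tert-butyl 16-bromoheptadec-16-enoate F10. Bromine–lithium exchange with t-BuLi (2 equiv, −78 °C) returns to the route at alkenyllithium 9.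

**Further compounds**

F1 | step 5 | lithium 16-iodoheptadec-16-enoate | C=C(I)CCCCCCCCCCCCCCC(=O)[O-].[Li+]
F2 | step 5 | lithium 16-lithioheptadec-16-enoate | [Li]C(=C)CCCCCCCCCCCCCCC(=O)[O-].[Li+]
F3 | step 5 | (±)-16-(1-hydroxy-2-methoxy-4-oxocyclobut-2-en-1-yl)heptadec-16-enoic acid | C=C(CCCCCCCCCCCCCCC(=O)O)C1(O)C(OC)=CC1=O
F4 | step 6 | (±)-tert-butyl 16-[2-methoxy-4-oxo-1-(trimethylsilyloxy)cyclobut-2-en-1-yl]heptadec-16-enoate | C=C(CCCCCCCCCCCCCCC(=O)OC(C)(C)C)C1(O[Si](C)(C)C)C(OC)=CC1=O
F5 | step 6 | tert-butyl (17Z)-18-methoxy-16-methylidene-20-oxo-17-(trimethylsilyloxy)icosa-17,19-dienoate | O=C=C/C(OC)=C(O[Si](C)(C)C)\C(=C)CCCCCCCCCCCCCCC(=O)OC(C)(C)C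
F6 | step 6 | tert-butyl 15-[3-methoxy-5-oxo-2-(trimethylsilyloxy)cyclohexa-1,3-dien-1-yl]pentadecanoate | COC1=CC(=O)CC(CCCCCCCCCCCCCCC(=O)OC(C)(C)C)=C1O[Si](C)(C)C
F7 | step 6 | tert-butyl 15-[5-hydroxy-3-methoxy-2-(trimethylsilyloxy)phenyl]pentadecanoate | COc1cc(O)cc(CCCCCCCCCCCCCCC(=O)OC(C)(C)C)c1O[Si](C)(C)C
F8 | step 3 | tert-butyl heptadec-16-ynoate | C#CCCCCCCCCCCCCCCC(=O)OC(C)(C)C
F9 | step 3 | tert-butyl (16Z)-17-(9-borabicyclo[3.3.1]nonan-9-yl)-16-bromoheptadec-16-enoate | Br/C(CCCCCCCCCCCCCCC(=O)OC(C)(C)C)=C\B1C2CCCC1CCC2
F10 | step 3 | tert-butyl 16-bromoheptadec-16-enoate | C=C(Br)CCCCCCCCCCCCCCC(=O)OC(C)(C)C
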